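**Retrosynthetic overview**
1. Target 19 ⇐ 15‑O‑TBS lactone 18 ⇐ isopropenyl carbinol 14: the isopropenyl methyl (C12) is oxidised and closes the lactone onto O6, as in germacrene A → germacrene A acid → costunolide. The lactone is the second ring formed.
2. 14 ⇐ acyclic, fully oxidised C15 chain 13 by C6–C7 bond formation: a carbonyl‑ene macrocyclisation (C6 aldehyde plus C7=C11 prenyl alkene, with hydrogen loss to the isopropenyl group) that copies the farnesyl C1→C10 closure. The ten‑membered carbocycle is the first ring formed.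
3. 13 ⇐ furan 11: the furan is a masked 4Z C3‑ketone/C6‑aldehyde, released with singlet oxygen.
4. 11 ⇐ bromofuran 3 + diol 8 (Heck reaction builds the 1E alkene) + (2R)‑2‑methylbutanoic acid 10.
5. 8 ⇐ prenal 4 + 2‑methoxypropene 5 (asymmetric acetone aldol sets C8), then vinyl Grignard (1,3‑anti, sets C10); 3 ⇐ furan‑3‑ylmethanol 1.

Numbering: germacrane numbering is used throughout (ring C1–C10; C11–C13 on C7; C14 on C10; C15 on C4); the target is 1E,4Z,6R,7R,8R,10R,2'R.
Assumption: the enantiomer of the binaphthyl Schiff‑base ligand in step 3 is the one that gives the 4R alcohol 7 (checked by Mosher ester analysis), and (2R)‑2‑methylbutanoic acid is bought enantiopure.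

**Step 1**
Reactants: 1 furan‑3‑ylmethanol
Product: 2 tert‑butyl(furan‑3‑ylmethoxy)dimethylsilane
Conditions: TBSCl (1.1 equiv), imidazole (1.5 equiv), CH2Cl2, 0 °C to rt
Reagents that add atoms: tert‑butyldimethylsilyl chloride, CC(C)(C)[Si](C)(C)Cl
Why: O‑silylation of the primary alcohol; the TBS ether keeps O15 from being oxidised in step 10 and from forming a lactol with C6 should the enal isomerise.

**Step 2**
Reactants: 2 tert‑butyl(furan‑3‑ylmethoxy)dimethylsilane
Product: 3 [(2‑bromofuran‑3‑yl)methoxy](tert‑butyl)dimethylsilane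
Conditions: NBS (1.05 equiv), DMF, −20 to 0 °C, dark
Reagents that add atoms: N‑bromosuccinimide, O=C1CCC(=O)N1Br
Why: Electrophilic aromatic bromination; a 3‑alkylfuran is attacked at the adjacent alpha position (C2), which is activated by both the ring oxygen and the alkyl group.

**Step 3**
Reactants: 4 3‑methylbut‑2‑enal (prenal); 5 2‑methoxypropene
Product: 7 (4R)‑4‑hydroxy‑6‑methylhept‑5‑en‑2‑one, via enol ether adduct 6 (not isolated)
Conditions: Ti(OiPr)4 (5 mol %), 2‑[(3,5‑di‑tert‑butyl‑2‑hydroxybenzylidene)amino]‑2'‑hydroxy‑1,1'‑binaphthyl (10 mol %), 2,6‑di‑tert‑butyl‑4‑methylpyridine (0.4 equiv), 5 as solvent, 0 °C; then 1 M aq HCl, Et2O, 0 °C, 5 min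
Reagents that add atoms: water, O
Why: Catalytic enantioselective acetone‑aldol addition (ene‑type addition of 2‑methoxypropene to the aldehyde bound to the chiral tetravalent titanium complex), in which the ligand shields one aldehyde face and sets C8 as R, followed by brief acid hydrolysis of the methyl enol ether 6 to the ketone.

**Step 4**
Reactants: 7 (4R)‑4‑hydroxy‑6‑methylhept‑5‑en‑2‑one
Product: 8 (3R,5R)‑3,7‑dimethylocta‑1,6‑diene‑3,5‑diol
Conditions: vinylMgBr (3.0 equiv), CH2Cl2/THF 4:1, −78 °C; then pH 7 buffer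
Reagents that add atoms: vinylmagnesium bromide, C=C[Mg]Br
Why: Chelation‑controlled (Cram‑chelate) Grignard 1,2‑addition, in which the magnesium alkoxide ties the ketone into a six‑membered chelate with the alkenyl group pseudo‑equatorial so that vinyl adds axially to give the 1,3‑anti diol (C10 = R); the minor syn diol is removed by chromatography.

**Step 5**
Reactants: 3 [(2‑bromofuran‑3‑yl)methoxy](tert‑butyl)dimethylsilane; 8 (3R,5R)‑3,7‑dimethylocta‑1,6‑diene‑3,5‑diol
Product: 9 (1E,3R,5R)‑1‑[3‑({[tert‑butyl(dimethyl)silyl]oxy}methyl)furan‑2‑yl]‑3,7‑dimethylocta‑1,6‑diene‑3,5‑diol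
Conditions: Pd(OAc)2 (5 mol %), P(o‑tol)3 (12 mol %), Et3N (2 equiv), MeCN, 80 °C
Reagents that add atoms: none
Why: Mizoroki–Heck reaction; zerovalent palladium inserts into the furyl C–Br bond, the furyl group adds to the terminal vinyl carbon and, because C10 carries no hydrogen, beta‑hydride elimination can only give the 1E alkene, while the trisubstituted alkene is inert.

**Step 6**
Reactants: 9 furyl diene diol; 10 (2R)‑2‑methylbutanoic acid
Product: 11 (1E,3R,5R)‑1‑[3‑({[tert‑butyl(dimethyl)silyl]oxy}methyl)furan‑2‑yl]‑3‑hydroxy‑3,7‑dimethylocta‑1,6‑dien‑5‑yl (2R)‑2‑methylbutanoate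
Conditions: DCC (1.3 equiv), DMAP (0.1 equiv), CH2Cl2, 0 °C
Reagents that add atoms: none
Why: Steglich esterification, selective for the secondary allylic hydroxyl over the tertiary one and touching no stereocentre; the diastereomeric ester from any residual (8S,10S) material is removed by chromatography.

**Step 7**
Reactants: 11 furyl ester
Product: 13 (4R,6R,7E,10Z)‑10‑({[tert‑butyl(dimethyl)silyl]oxy}methyl)‑6‑hydroxy‑2,6‑dimethyl‑9,12‑dioxododeca‑2,7,10‑trien‑4‑yl (2R)‑2‑methylbutanoate, via furan endoperoxide 12 (not isolated)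
Conditions: O2, hν (white LED), tetraphenylporphyrin (0.5 mol %), CH2Cl2, −78 °C; then Me2S (3 equiv), −78 to 0 °C; rapid filtration through neutral silica, used at once
Reagents that add atoms: dioxygen, O=O
Why: Singlet‑oxygen [4+2] cycloaddition to the furan and reductive opening of the endoperoxide (furan to cis‑enedione oxidation), which delivers the C3 ketone and the C6 aldehyde with the 4Z geometry fixed by the former ring; the furan reacts far faster than the trisubstituted alkene.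

**Step 8**
Reactants: 13 acyclic Z‑keto‑enal
Product: 14 (1E,4Z,6R,7S,8R,10R)‑15‑[(tert‑butyldimethylsilyl)oxy]‑6,10‑dihydroxy‑3‑oxogermacra‑1,4,11(13)‑trien‑8‑yl (2R)‑2‑methylbutanoate
Conditions: Me2AlCl (3.0 equiv), CH2Cl2, 13 added over 8 h to 2 mM final concentration, −78 to −30 °C; aq Rochelle salt
Reagents that add atoms: none
Why: Proposed new method: a Lewis‑acid carbonyl‑ene macrocyclisation closing a ten‑membered ring, in which the Me2AlCl‑bound C6 aldehyde (strongly activated by the cis‑4‑oxo group) is attacked by C7 of the only electron‑rich alkene while a hydrogen of the E‑methyl on C11 shifts to oxygen through a chair six‑membered transition state with both chain arms pseudo‑equatorial (this gives the 6,7‑relationship of the later trans‑lactone, 6R), and 1,3‑allylic strain holds H8 in the alkene plane so that C6 adds anti to C9 on the side of the acyloxy group (this sets C7, labelled 7S here only because of CIP priorities); the closest known reactions are Me2AlCl‑promoted ene cyclisations of aldehydes onto trisubstituted alkenes and Lewis‑acid ene macrocyclisations of prenyl‑terminated ynals to 12‑ to 16‑membered rings, so ring size and stereochemical outcome are the untested points.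

**Step 9**
Reactants: 14 ten‑membered isopropenyl carbinol
Product: 15 (1E,4Z,6R,7S,8R,10R)‑15‑[(tert‑butyldimethylsilyl)oxy]‑6,10,12‑trihydroxy‑3‑oxogermacra‑1,4,11(13)‑trien‑8‑yl (2R)‑2‑methylbutanoate
Conditions: SeO2 (0.2 equiv), t‑BuOOH (3 equiv, decane solution), CH2Cl2, 0 °C to rt
Reagents that add atoms: tert‑butyl hydroperoxide, CC(C)(C)OO; selenium dioxide (catalytic oxygen carrier), O=[Se]=O
Why: Selenium dioxide allylic oxidation (ene reaction, then [2,3]‑sigmatropic shift) of the only electron‑rich alkene, which hydroxylates the methyl of the isopropenyl group (the future C12) in preference to the hindered C7 methine and leaves both enone alkenes untouched.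

**Step 10**
Reactants: 15 C12 allylic alcohol
Product: 18 [(3aR,4R,6R,7E,10Z,11aR)‑10‑({[tert‑butyl(dimethyl)silyl]oxy}methyl)‑6‑hydroxy‑6‑methyl‑3‑methylidene‑2,9‑dioxo‑2,3,3a,4,5,6,9,11a‑octahydrocyclodeca[b]furan‑4‑yl] (2R)‑2‑methylbutanoate, via hydroxy enal 16 (not isolated), via lactol 17 (not isolated)
Conditions: TEMPO (0.2 equiv), PhI(OAc)2 (2.5 equiv), CH2Cl2, rt
Reagents that add atoms: none
Why: TEMPO‑catalysed oxidative lactonisation of a 1,4‑diol, in which the primary allylic alcohol is oxidised selectively to the enal, the 6‑OH closes the lactol and a second oxidation gives the alpha‑methylene‑gamma‑lactone; the C8 ester blocks the alternative 12,8‑closure.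

**Step 11**
Reactants: 18 15‑O‑TBS lactone
Product: 19 [(3aR,4R,6R,7E,10Z,11aR)‑6‑hydroxy‑10‑(hydroxymethyl)‑6‑methyl‑3‑methylidene‑2,9‑dioxo‑2,3,3a,4,5,6,9,11a‑octahydrocyclodeca[b]furan‑4‑yl] (2R)‑2‑methylbutanoate (target, CNP0232405.1)
Conditions: HF·pyridine, THF/pyridine, 0 °C to rt
Reagents that add atoms: none
Why: Fluoride‑mediated silyl ether cleavage under buffered conditions that spare the alpha‑methylene lactone, the cross‑conjugated dienone and both esters.

**Compound list**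
1 | furan‑3‑ylmethanol | OCc1ccoc1 | starting material
2 | tert‑butyl(furan‑3‑ylmethoxy)dimethylsilane | CC(C)(C)[Si](C)(C)OCc1ccoc1 | intermediate
3 | [(2‑bromofuran‑3‑yl)methoxy](tert‑butyl)dimethylsilane | CC(C)(C)[Si](C)(C)OCc1ccoc1Br | intermediate
4 | 3‑methylbut‑2‑enal (prenal) | CC(C)=CC=O | starting material
5 | 2‑methoxypropene | COC(C)=C | starting material
6 | (4R)‑2‑methoxy‑6‑methylhepta‑1,5‑dien‑4‑ol (enol ether adduct, not isolated) | C=C(OC)C[C@@H](O)C=C(C)C | intermediate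
7 | (4R)‑4‑hydroxy‑6‑methylhept‑5‑en‑2‑one | CC(=O)C[C@@H](O)C=C(C)C | intermediate
8 | (3R,5R)‑3,7‑dimethylocta‑1,6‑diene‑3,5‑diol | C=C[C@](C)(O)C[C@@H](O)C=C(C)C | intermediate
9 | (1E,3R,5R)‑1‑[3‑({[tert‑butyl(dimethyl)silyl]oxy}methyl)furan‑2‑yl]‑3,7‑dimethylocta‑1,6‑diene‑3,5‑diol | CC(C)(C)[Si](C)(C)OCc1ccoc1/C=C/[C@](C)(O)C[C@@H](O)C=C(C)C | intermediate
10 | (2R)‑2‑methylbutanoic acid | CC[C@@H](C)C(=O)O | starting material
11 | (1E,3R,5R)‑1‑[3‑({[tert‑butyl(dimethyl)silyl]oxy}methyl)furan‑2‑yl]‑3‑hydroxy‑3,7‑dimethylocta‑1,6‑dien‑5‑yl (2R)‑2‑methylbutanoate | CC(C)(C)[Si](C)(C)OCc1ccoc1/C=C/[C@](C)(O)C[C@@H](OC(=O)[C@H](C)CC)C=C(C)C | intermediate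
12 | furan endoperoxide of 11 (2,3,7‑trioxabicyclo[2.2.1]hept‑5‑ene; bridgehead configuration not defined; not isolated) | CC(C)(C)[Si](C)(C)OCC1=CC2OOC1(O2)/C=C/[C@](C)(O)C[C@@H](OC(=O)[C@H](C)CC)C=C(C)C | intermediate
13 | (4R,6R,7E,10Z)‑10‑({[tert‑butyl(dimethyl)silyl]oxy}methyl)‑6‑hydroxy‑2,6‑dimethyl‑9,12‑dioxododeca‑2,7,10‑trien‑4‑yl (2R)‑2‑methylbutanoate | O=C/C=C(/CO[Si](C)(C)C(C)(C)C)C(=O)/C=C/[C@](C)(O)C[C@@H](OC(=O)[C@H](C)CC)C=C(C)C | intermediate
14 | (1E,4Z,6R,7S,8R,10R)‑15‑[(tert‑butyldimethylsilyl)oxy]‑6,10‑dihydroxy‑3‑oxogermacra‑1,4,11(13)‑trien‑8‑yl (2R)‑2‑methylbutanoate (ten‑membered ring, free 6‑OH, isopropenyl on C7) | O[C@@H]1/C=C(/CO[Si](C)(C)C(C)(C)C)C(=O)/C=C/[C@](C)(O)C[C@@H](OC(=O)[C@H](C)CC)[C@H]1C(C)=C | intermediate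
15 | (1E,4Z,6R,7S,8R,10R)‑15‑[(tert‑butyldimethylsilyl)oxy]‑6,10,12‑trihydroxy‑3‑oxogermacra‑1,4,11(13)‑trien‑8‑yl (2R)‑2‑methylbutanoate | O[C@@H]1/C=C(/CO[Si](C)(C)C(C)(C)C)C(=O)/C=C/[C@](C)(O)C[C@@H](OC(=O)[C@H](C)CC)[C@H]1C(CO)=C | intermediate
16 | (1E,4Z,6R,7S,8R,10R)‑15‑[(tert‑butyldimethylsilyl)oxy]‑6,10‑dihydroxy‑3,12‑dioxogermacra‑1,4,11(13)‑trien‑8‑yl (2R)‑2‑methylbutanoate (hydroxy enal, not isolated) | O[C@@H]1/C=C(/CO[Si](C)(C)C(C)(C)C)C(=O)/C=C/[C@](C)(O)C[C@@H](OC(=O)[C@H](C)CC)[C@H]1C(C=O)=C | intermediate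
17 | 12‑hydroxy‑12,6‑epoxy lactol of 16 (6R,7R,8R,10R; C12 epimers; not isolated) | C=C1C(O)O[C@@H]2/C=C(/CO[Si](C)(C)C(C)(C)C)C(=O)/C=C/[C@](C)(O)C[C@@H](OC(=O)[C@H](C)CC)[C@@H]12 | intermediate
18 | [(3aR,4R,6R,7E,10Z,11aR)‑10‑({[tert‑butyl(dimethyl)silyl]oxy}methyl)‑6‑hydroxy‑6‑methyl‑3‑methylidene‑2,9‑dioxo‑2,3,3a,4,5,6,9,11a‑octahydrocyclodeca[b]furan‑4‑yl] (2R)‑2‑methylbutanoate | C=C1C(=O)O[C@@H]2/C=C(/CO[Si](C)(C)C(C)(C)C)C(=O)/C=C/[C@](C)(O)C[C@@H](OC(=O)[C@H](C)CC)[C@@H]12 | intermediate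
19 | [(3aR,4R,6R,7E,10Z,11aR)‑6‑hydroxy‑10‑(hydroxymethyl)‑6‑methyl‑3‑methylidene‑2,9‑dioxo‑2,3,3a,4,5,6,9,11a‑octahydrocyclodeca[b]furan‑4‑yl] (2R)‑2‑methylbutanoate | C=C1C(=O)O[C@@H]2/C=C(/CO)C(=O)/C=C/[C@](C)(O)C[C@@H](OC(=O)[C@H](C)CC)[C@@H]12 | target

**Step count**
Total: 11 steps. Longest linear sequence: 9 steps (steps 3–11 from prenal; equally steps 1, 2, 5–11 from furan‑3‑ylmethanol).

**Three steps most likely to fail, with fallbacks**

Step 8 (carbonyl‑ene macrocyclisation) is the largest risk. It can fail through Z‑to‑E isomerisation of the enal, methyl transfer from aluminium, ionisation or neighbouring‑group capture by the allylic ester, or attack on the wrong alkene face. The fallback replaces the cationic closure by an organometallic closure of the same C6–C7 bond; it sets out from 11 and returns at 14. SeO2 (0.2 equiv)/t‑BuOOH in CH2Cl2 oxidises the E‑methyl of the prenyl unit of 11 to the E‑allylic alcohol F1. CBr4/PPh3 with 2,6‑lutidine at −20 °C converts it into the allylic bromide F2. Photo‑oxygenation and Me2S reduction as in step 7 (−78 °C, where the bromide is inert) unmask the bromo keto‑aldehyde F3. Indium powder in THF/H2O at high dilution then gives an intramolecular Barbier allylation in which the allylindium adds through its gamma carbon (C7) to the C6 aldehyde; this forms the same ring and the same isopropenyl group, that is 14, and steps 9–11 follow.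

Step 7 (furan unmasking) can fail by competing ene oxidation of the prenyl alkene or because the Z‑keto‑enal 13 does not survive isolation. The fallback goes through a storable masked form; it sets out from 11 and returns at 13. Br2 (1.0 equiv) with Na2CO3 in MeOH at −78 °C (oxidative 2,5‑dimethoxylation of the furan) gives the 2,5‑dimethoxy‑2,5‑dihydrofuran F4 as a mixture of acetal isomers that can be purified and stored. Hydrolysis with PPTS in wet acetone at 0 °C releases 13 with the Z geometry just before it is fed into step 8.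

Step 9 (selenium dioxide oxidation of 14) can fail by attack at other positions or by decomposition of the sensitive macrocycle. The fallback replaces the oxo‑ene chemistry by ene‑chlorination and N‑oxide oxidation; it sets out from 14 and returns at 17. Ca(OCl)2 with solid CO2 in CH2Cl2/H2O at 0 °C (HOCl ene‑type chlorination of the isopropenyl group, inert to enones) gives the allylic chloride F5. Trimethylamine N‑oxide in DMSO at rt converts the CH2Cl group into the aldehyde 16, which closes onto the 6‑OH to give lactol 17. Lactol 17 is oxidised to 18 under the conditions of step 10.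

**Further compounds**
F1 | step 8 | (1E,3R,5R,6E)‑1‑[3‑({[tert‑butyl(dimethyl)silyl]oxy}methyl)furan‑2‑yl]‑3,8‑dihydroxy‑3,7‑dimethylocta‑1,6‑dien‑5‑yl (2R)‑2‑methylbutanoate | CC(C)(C)[Si](C)(C)OCc1ccoc1/C=C/[C@](C)(O)C[C@@H](OC(=O)[C@H](C)CC)/C=C(\C)CO
F2 | step 8 | (1E,3R,5R,6E)‑8‑bromo‑1‑[3‑({[tert‑butyl(dimethyl)silyl]oxy}methyl)furan‑2‑yl]‑3‑hydroxy‑3,7‑dimethylocta‑1,6‑dien‑5‑yl (2R)‑2‑methylbutanoate | CC(C)(C)[Si](C)(C)OCc1ccoc1/C=C/[C@](C)(O)C[C@@H](OC(=O)[C@H](C)CC)/C=C(\C)CBr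
F3 | step 8 | (2E,4R,6R,7E,10Z)‑1‑bromo‑10‑({[tert‑butyl(dimethyl)silyl]oxy}methyl)‑6‑hydroxy‑2,6‑dimethyl‑9,12‑dioxododeca‑2,7,10‑trien‑4‑yl (2R)‑2‑methylbutanoate | O=C/C=C(/CO[Si](C)(C)C(C)(C)C)C(=O)/C=C/[C@](C)(O)C[C@@H](OC(=O)[C@H](C)CC)/C=C(\C)CBr
F4 | step 7 | (1E,3R,5R)‑1‑[3‑({[tert‑butyl(dimethyl)silyl]oxy}methyl)‑2,5‑dimethoxy‑2,5‑dihydrofuran‑2‑yl]‑3‑hydroxy‑3,7‑dimethylocta‑1,6‑dien‑5‑yl (2R)‑2‑methylbutanoate (acetal isomers) | COC1C=C(CO[Si](C)(C)C(C)(C)C)C(OC)(O1)/C=C/[C@](C)(O)C[C@@H](OC(=O)[C@H](C)CC)C=C(C)C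
F5 | step 9 | (1E,4Z,6R,7S,8R,10R)‑15‑[(tert‑butyldimethylsilyl)oxy]‑12‑chloro‑6,10‑dihydroxy‑3‑oxogermacra‑1,4,11(13)‑trien‑8‑yl (2R)‑2‑methylbutanoate | O[C@@H]1/C=C(/CO[Si](C)(C)C(C)(C)C)C(=O)/C=C/[C@](C)(O)C[C@@H](OC(=O)[C@H](C)CC)[C@H]1C(CCl)=C
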